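By 10 h, how far each flask below has come depends on how much solid substrate passes into product per hour.

| flask | solid substrate | coupling partner | initiator | remark | time |
|---|---|---|---|---|---|
| violet | 0.22 M | 1 M | 2 mM | run made earlier |  |
| grey | 1.2 M | 1 M | 2 mM | run made earlier |  |
| Tuesday's | 0.20 M | 1.00 M | 2.0 mM |  | 10 h |
| Friday's | 0.40 M | 1.00 M | 2.0 mM |  | 10 h |
| Sunday's | 0.80 M | 1.00 M | 2.0 mM |  | 10 h |

- violet (time / h: product / %, solid substrate / %): 0.500: 10.0, 67.3; 1.00: 28.4, 44.9; 2.00: 67.2, 5.5; 4.00: 98.9, 1.3; 8.00: 99.9, 0.5
- grey (time / h: product / %, solid substrate / %): 0.667: 4.0, 92.7; 2.00: 11.2, 83.2; 3.00: 15.9, 75.9; 5.00: 30.6, 63.0; 8.00: 48.5, 46.9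

(standard deviation of a reading: 1 percentage point)

- at the start none of the solid substrate is in solution
- a step back or a flat step of under half a percent of the largest counts as no turn
- a reading or a percentage of product counts all its forms, free or not
- the concentration of product that is asked is that of its free form alone
- "hardly changes" means that all values lie within two and a half points (for a concentration: within two and a half percent of the largest)
- a step back or a flat step of under half a percent of the largest counts as no turn

* [product] (only what is free in solution) at the end for Tuesday's, Friday's, Sunday's, in this order
* the course of these numbers from the first flask to the last (falls, then rises / falls all the way / rises, then falls / hardly changes / rises all the way)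

The grey run offers two ways to that rate between 2.00 h and 8.00 h. Product gains 0.0746 M h⁻¹, and solid substrate loses 0.0726 M h⁻¹. These are separate readings, and their difference of 0.00200 M h⁻¹ lies within the 0.00283 M h⁻¹ that the scatter allows.

Up to 0.667 h the two ways part. In the grey run product holds 0.0480 M, less than the 0.0876 M gone from the solid. The solid reading cheats there: its fall includes material that has left the solid and shows in neither reading. Later this uncounted amount stays near 0.0672 M at 2.00 h and 0.0552 M at 8.00 h, so the late window is clear of that filling.

The mean, 0.0736 M h⁻¹, is the feed rate: product made per hour while solid stands in the flask. Dividing each charge by it gives a finishing time of 2.72 h for Tuesday's, 5.43 h for Friday's and 10.9 h for Sunday's, the last beyond 10 h. This reckoning commits to total c(product) of 0.20 M, 0.40 M and 0.736 M. The readings count all forms of product, so it sets no figure for the free part.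

The forecast gives 0.198 M, 0.398 M and 0.73 M as free product, with the course rises all the way, and calls the rate “effectively zero order, with the solution saturated”.

The flask gives 0.00700 M, 0.00700 M and 0.00932 M, and the course rises all the way.

    initiator → 2 initiating radical (k = 0.00128 min⁻¹)
    starting material + initiating radical → capped initiator + first chain carrier (k = 1.45 × 10⁶ L mol⁻¹ s⁻¹)
    coupling partner + first chain carrier → product + second chain carrier (k = 3.15 × 10⁵ L mol⁻¹ min⁻¹)
    starting material + second chain carrier → by-product + first chain carrier (k = 29600 L mol⁻¹ s⁻¹)
    2 first chain carrier → ended chains A (k = 2.00 × 10⁸ L mol⁻¹ s⁻¹)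
    2 second chain carrier → ended chains B (k = 2.00 × 10⁸ L mol⁻¹ s⁻¹)
    crystals ⇌ product, rate k7*(cs7 - [product]) while solid is left; crystals form when [product] > cs7 (solubility = 7.00 mM, k = 0.346 min⁻¹)
    solid substrate ⇌ starting material, rate k8*(cs8 - [starting material]) while solid is left; crystals form when [starting material] > cs8 (solubility = 0.0940 M, k = 0.0406 min⁻¹)

Tuesday's and Friday's have finishing times under 10 h; their limiting reagent, solid substrate, stands at 0%, and free product equals the crystal solubility, 7.0 mM. Sunday's still holds 6.02% solid substrate at the end, and its free product stands 0.00232 M above that solubility, while the feed rate over the crystal rate constant, the excess at which crystals grow at that feed rate, gives 0.00355 M. On Friday's, the feed rate puts product at 92.0% of the charge after 5.00 h, and the flask holds 91.6%; on Sunday's it puts product at 92.0% after 10.0 h, and the flask holds 84.7%.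

All runs stem from a simulated flask with made-up constants; the scatter is artificial.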